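Each chain begun uses up one initiator, so chains begun plus initiator left stay at the charge. Your average length is therefore monomer in chains over initiator spent, and you need the clock that spends initiator.

| flask | free monomer | protic impurity | initiator | remark | time |
|---|---|---|---|---|---|
| green | 0.30 M (fed, over 4.0 h) | 0.015 M | 5 mM | run made earlier |  |
| ochre | 0.30 M (fed, over 4.0 h) | 0.015 M | 11 mM | run made earlier |  |
| amber | 0.30 M (fed, over 4.0 h) | 0.022 M | 7.5 mM | run made earlier |  |
| autumn | 0.30 M (fed, over 4.0 h) | 0.0150 M | 7.5 mM |  | 4.0 h |
| winter | 0.30 M (fed, over 12 h) | 0.0150 M | 7.5 mM |  | 4.0 h |

| run | time / h | monomer in chains / % | free monomer / % |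
|---|---|---|---|
| green | 0.500 | 0.2 | 11.9 |
| green | 1.00 | 0.2 | 22.8 |
| green | 1.50 | 1.2 | 33.8 |
| green | 2.00 | 0.9 | 44.3 |
| green | 2.50 | 2.3 | 55.1 |
| green | 3.00 | 2.4 | 66.9 |
| ochre | 0.500 | 0 | 13.1 |
| ochre | 1.00 | 0.8 | 23.0 |
| ochre | 1.50 | 1.1 | 34.1 |
| ochre | 2.00 | 3.4 | 43.9 |
| ochre | 2.50 | 4.9 | 53.9 |
| ochre | 3.00 | 6.8 | 64.4 |
| amber | 0.250 | 0 | 6.3 |
| amber | 0.500 | 0 | 11.9 |
| amber | 0.833 | 1.0 | 19.6 |
| amber | 1.50 | 0.8 | 32.7 |
| amber | 3.00 | 4.6 | 63.3 |

(scatter of a reading: 0.5 percentage points)

- the average divides the monomer in chains by the number of chains begun, living and dead together
- percentages count the whole charge, also what has not yet gone in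
- the earlier runs do not show the number of chains; that part of a forecast is a guess

- which of the two ends with the longer chains by the average number of monomer units in a chain (chains begun, living or dead) ("neither" if they lie within 10%) (autumn / winter / neither)
- average number of monomer units in a chain (chains begun, living or dead) at the end, autumn
- average number of monomer units in a chain (chains begun, living or dead) at the end, winter

A steady feed with little lost makes free monomer a ramp, and the area under a ramp is half the feed rate times time squared. By 4.0 h autumn has 0.600 M·h and winter 0.200 M·h, a third of it. Call this the exposure, free monomer integrated over time. If a chain starts when free monomer meets initiator, the logarithm of the initiator left falls in a straight line with exposure, a pseudo-first-order decay with exposure as its clock.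

Now run it slowly. In the first instants free monomer has just arrived, and exposure grows as the square of time, so few chains start. Something else takes monomer too. By 3.00 h amber misses 21.3 mM from both columns, on the scale of its 0.022 M of protic impurity, so the ramp runs a little high.

In the middle you can read a constant. Amber's 4.6% in chains, over its initiator and its exposure so far, gives about 6.46 /M/h. That reading counts every unit as a start, so it overstates the starting constant, and I use it knowingly.

At the end this constant leaves about 2.07% of the initiator in autumn and 27.5% in winter. Chains begun are then 7.34 mM and 5.44 mM. The same constant, with initiator held at its charge, puts 29.1 mM and 9.69 mM in chains. My reckoning is about 3.96 units for autumn and 1.78 for winter, so autumn is longer.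

The forecast also names autumn, with 3.3 and 1.3 units, a lower winter figure than mine, and says “The chain count is a guess”.

The flask gives autumn, with 3.63 units for autumn and 1.87 for winter.

    living end → dead end (k = 0.0470 /min)
    free monomer + living end → monomer in chains + living end, rate k2*[living end]*[free monomer] (k = 0.850 /M/min)
    free monomer + initiator → living end + monomer in chains (k = 0.0540 /M/min)
    protic impurity + free monomer → quenched substrate (k = 0.160 /M/min)

The gap comes from the dosing time: take winter's longer dosing away, so that it is dosed over autumn's 4.0 h, and it gives 3.63 units, not 1.87. Autumn's 18% of initiator left, over its exposure, gives a logarithmic slope of 2.87 /M/h, and winter's exposure then leaves 56.3%, where the flask holds 58%. Left on, the autumn flask holds free monomer at 87.6% at 4.00 h and 84.9% at 6.00 h, which adds about 0.517 M·h of exposure. The slope then leaves 4.05%, and that flask holds 3.4%.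

Readings and results come from a simulation for an exercise, and the scatter is random.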